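**Retrosynthetic overview**

1. Target acid ⇐ its methyl ester (saponification is the last step).
2. Aryl–furan bond ⇐ C–H borylation at furan C5 of the 3-alkylfuran ester, then Suzuki–Miyaura coupling with 2-bromohydroquinone (one step from hydroquinone).
3. Key disconnection, two bonds at once (C3–C4 and C5–C6) ⇐ a nickel-catalysed radical three-component coupling of 3-vinylfuran, methyl (S)-3-bromo-2-methylpropanoate (brings C2) and prenyl chloride; the chiral ligand sets C5.
4. 3-Vinylfuran ⇐ furan-3-carbaldehyde (Wittig).
5. Rings: none is built; the furan and benzene rings are bought and joined in the last-but-one step.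

Assumption: the sense of induction of the chiral nickel catalyst in the key step cannot be predicted, so the ligand antipode that gives 5R is fixed in a pilot run (the C5 epimers are diastereomers, read against the fixed C2 centre; any minor epimer is removed by preparative HPLC).

**Route**

Step 1
Reactants: 1 furan-3-carbaldehyde
Product: 2 3-ethenylfuran (3-vinylfuran)
Conditions: MePPh3Br (1.2 equiv), KOtBu (1.15 equiv), Et2O, 0 °C, then 1, 0 °C→rt; distil (bp ≈ 93 °C), store cold over BHT
Reagents that add atoms: methyltriphenylphosphonium bromide, C[P+](c1ccccc1)(c1ccccc1)c1ccccc1.[Br-] (supplies the CH2 carbon)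
Why: Wittig methylenation; the non-stabilised ylide adds to the aldehyde and the oxaphosphetane collapses to the terminal alkene and Ph3PO, with no stereocentre involved.

Step 2
Reactants: 2 3-ethenylfuran (3.0 equiv); 3 methyl (2S)-3-bromo-2-methylpropanoate (limiting); 4 1-chloro-3-methylbut-2-ene (prenyl chloride, 1.5 equiv)
Product: 5 methyl (2R,5R)-5-(furan-3-yl)-2,8-dimethylnon-7-enoate
Conditions: NiBr2·diglyme (5 mol%), cyclopropane-1,1-diyl-bridged indanyl bis(oxazoline) (IndaBOX, matched antipode, 6 mol%), tetrakis(dimethylamino)ethylene (TDAE, 1.5 equiv), DMA (0.3 M in 3), 5 °C→rt, Ar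
Reagents that add atoms: none
Why: Proposed new method: nickel-catalysed enantioselective reductive three-component dicarbofunctionalisation (alkyl–allylation) of a vinyl heteroarene — zerovalent nickel adds oxidatively to 4 to give a ligand-bound divalent nickel prenyl complex, its one-electron-reduced (monovalent) form abstracts bromine from 3, the primary radical (radical site β to C2, so the bought stereocentre is untouched) adds to the CH2 terminus of 2 (k ≈ 1e5 M−1 s−1; 2 is held near 1 M and nickel near 15 mM so that addition outruns direct capture by nickel), the furylic radical is captured by the chiral divalent nickel prenyl complex, and the trivalent nickel intermediate reductively eliminates at the unhindered CH2 allyl terminus inside the bis(oxazoline) pocket, which sets C5 under catalyst control (5R with the matched antipode); the closest known reaction types are bis(oxazoline)–nickel enantioselective reductive cross-couplings of benzylic radicals with C(sp2) halides, asymmetric reductive three-component alkyl–arylation of vinylarenes, and linear-selective nickel-catalysed reductive allylation of alkyl halides.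

Step 3
Reactants: 6 benzene-1,4-diol (hydroquinone)
Product: 7 2-bromobenzene-1,4-diol
Conditions: Br2 (1.0 equiv), Et2O/CHCl3, 0 °C→rt; aq Na2S2O4 wash; recrystallise
Reagents that add atoms: bromine, BrBr
Why: Electrophilic aromatic bromination of the doubly activated ring; all four ring positions are equivalent, and one equivalent at 0 °C keeps dibromide low (any quinone formed is returned by the dithionite wash).

Step 4
Reactants: 5 methyl (2R,5R)-5-(furan-3-yl)-2,8-dimethylnon-7-enoate; 7 2-bromobenzene-1,4-diol (1.2 equiv)
Product: 9 methyl (2R,5R)-5-[5-(2,5-dihydroxyphenyl)furan-3-yl]-2,8-dimethylnon-7-enoate, via furyl pinacol boronate 8 (not isolated)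
Conditions: [Ir(OMe)(cod)]2 (1.5 mol%), 4,4'-di-tert-butyl-2,2'-bipyridine (3 mol%), HBpin (1.5 equiv), THF, rt; then 7, Pd(OAc)2 (3 mol%), SPhos (6 mol%), degassed aq K3PO4 (5 equiv), 40 °C, Ar
Reagents that add atoms: pinacolborane, CC1(C)OBOC1(C)C (its boron and pinacol are carried only by 8 and are lost again in the coupling)
Why: Iridium-catalysed C–H borylation is sterically governed and takes the furan α-C–H remote from the branched substituent (C5, not the flanked C2); the 2-furyl boronate is then used at once in a Suzuki–Miyaura coupling with a fast SPhos catalyst before it can protodeboronate, and both stereocentres are spectators.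

Step 5
Reactants: 9 methyl (2R,5R)-5-[5-(2,5-dihydroxyphenyl)furan-3-yl]-2,8-dimethylnon-7-enoate
Product: 10 (2R,5R)-5-[5-(2,5-dihydroxyphenyl)furan-3-yl]-2,8-dimethylnon-7-enoic acid
Conditions: LiOH·H2O (4 equiv), degassed THF/MeOH/H2O (3:1:1), 0 °C→rt, Ar; then 1 M HCl/aq Na2S2O4 to pH 3
Reagents that add atoms: lithium hydroxide, [Li+].[OH-] (its oxygen becomes the acid OH)
Why: Ester saponification (acyl substitution by hydroxide); the carboxylate formed is not enolised under these mild conditions so C2 is retained, and degassing plus the dithionite/acid quench keeps the hydroquinone reduced.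

**Compound list**

1 | furan-3-carbaldehyde | O=Cc1ccoc1 | starting material
2 | 3-ethenylfuran (3-vinylfuran) | C=Cc1ccoc1 | intermediate
3 | methyl (2S)-3-bromo-2-methylpropanoate | BrC[C@@H](C)C(=O)OC | starting material
4 | 1-chloro-3-methylbut-2-ene (prenyl chloride) | CC(C)=CCCl | starting material
5 | methyl (2R,5R)-5-(furan-3-yl)-2,8-dimethylnon-7-enoate | CC(C)=CC[C@@H](CC[C@@H](C)C(=O)OC)c1ccoc1 | intermediate
6 | benzene-1,4-diol (hydroquinone) | Oc1ccc(O)cc1 | starting material
7 | 2-bromobenzene-1,4-diol | Oc1ccc(O)c(Br)c1 | intermediate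
8 | methyl (2R,5R)-2,8-dimethyl-5-[5-(4,4,5,5-tetramethyl-1,3,2-dioxaborolan-2-yl)furan-3-yl]non-7-enoate (not isolated) | CC(C)=CC[C@@H](CC[C@@H](C)C(=O)OC)c1coc(B2OC(C)(C)C(C)(C)O2)c1 | intermediate
9 | methyl (2R,5R)-5-[5-(2,5-dihydroxyphenyl)furan-3-yl]-2,8-dimethylnon-7-enoate | CC(C)=CC[C@@H](CC[C@@H](C)C(=O)OC)c1coc(-c2cc(O)ccc2O)c1 | intermediate
10 | (2R,5R)-5-[5-(2,5-dihydroxyphenyl)furan-3-yl]-2,8-dimethylnon-7-enoic acid | CC(C)=CC[C@@H](CC[C@@H](C)C(=O)O)c1coc(-c2cc(O)ccc2O)c1 | target

**Totals**

Total step count: 5. Longest linear sequence: 4 steps (1 → 2 → 5 → 9 → 10); step 3 is a one-step side branch.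

**Steps most likely to fail, with fallbacks**

Step 2 is the greatest risk. The primary radical from 3 may be captured by nickel before it adds to 2, giving the two-component prenylation product, and the induction at C5 is untested.

The fallback sets out from 2 (and uses 3) and comes back at 5. It replaces the three-component step by a polar copper–boryl addition followed by a two-component radical alkyl–alkyl coupling:
- CuCl with a chiral bisphosphine, NaOtBu, B2pin2 and allyl diethyl phosphate adds boron and allyl enantioselectively across 2, giving 2-[(2R)-2-(furan-3-yl)pent-4-en-1-yl]-4,4,5,5-tetramethyl-1,3,2-dioxaborolane F1.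
- Cross-metathesis with excess 2-methylbut-2-ene (second-generation Grubbs catalyst, 40 °C) turns allyl into prenyl, giving 2-[(2R)-2-(furan-3-yl)-5-methylhex-4-en-1-yl]-4,4,5,5-tetramethyl-1,3,2-dioxaborolane F2.
- NaBO3·4H2O in THF/H2O gives (2R)-2-(furan-3-yl)-5-methylhex-4-en-1-ol F3.
- I2, PPh3 and imidazole give 3-[(2R)-1-iodo-5-methylhex-4-en-2-yl]furan F4.
- Zinc dust (iodine-activated, DMA) inserts into 3 to give [(2S)-3-methoxy-2-methyl-3-oxopropyl]zinc bromide F5. A Negishi coupling of F4 with F5 (Ni(cod)2, s-Bu-Pybox, DMA, rt; the C4 radical from F4 is captured at nickel) forms the C3–C4 bond and gives 5.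

Step 4 is the second risk. The 2-furyl boronate can protodeboronate, and the unprotected, electron-rich bromohydroquinone is a slow and oxidation-prone coupling partner.

The fallback sets out from 5 and comes back at 9. It drops boron and palladium and uses the quinone as the aryl source. Sc(OTf)3 (5 mol%) catalyses Friedel–Crafts-type conjugate addition of furan C5 of 5 to 1,4-benzoquinone (2.2 equiv, MeCN, rt). The excess quinone oxidises the adduct to methyl (2R,5R)-5-[5-(3,6-dioxocyclohexa-1,4-dien-1-yl)furan-3-yl]-2,8-dimethylnon-7-enoate F6, which an aqueous Na2S2O4 wash reduces to 9. The isomer from attack at the flanked furan C2 is expected as a by-product and must be separated.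

Step 5 is the third risk. The furyl-hydroquinone is air-sensitive as its phenolate under LiOH, and C2 is an epimerisable centre.

The fallback sets out from 5 and comes back at 10. It hydrolyses the ester before the arene is installed:
- LiOH on 5 gives (2R,5R)-5-(furan-3-yl)-2,8-dimethylnon-7-enoic acid F7.
- HBpin (2.5 equiv) with [Ir(OMe)(cod)]2 and 4,4'-di-tert-butyl-2,2'-bipyridine masks the acid as its pinacolboryl ester and borylates furan C5, giving 4,4,5,5-tetramethyl-1,3,2-dioxaborolan-2-yl (2R,5R)-2,8-dimethyl-5-[5-(4,4,5,5-tetramethyl-1,3,2-dioxaborolan-2-yl)furan-3-yl]non-7-enoate F8, which is not isolated.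
- Suzuki–Miyaura coupling of F8 with 7 (Pd(OAc)2, SPhos, aq K3PO4, 40 °C) and a mildly acidic work-up, which also cleaves the acyloxyborane, give 10 directly, so the hydroquinone never meets LiOH.

**Further compounds**

F1 | step 2 | 2-[(2R)-2-(furan-3-yl)pent-4-en-1-yl]-4,4,5,5-tetramethyl-1,3,2-dioxaborolane | C=CC[C@@H](CB1OC(C)(C)C(C)(C)O1)c1ccoc1
F2 | step 2 | 2-[(2R)-2-(furan-3-yl)-5-methylhex-4-en-1-yl]-4,4,5,5-tetramethyl-1,3,2-dioxaborolane | CC(C)=CC[C@@H](CB1OC(C)(C)C(C)(C)O1)c1ccoc1
F3 | step 2 | (2R)-2-(furan-3-yl)-5-methylhex-4-en-1-ol | CC(C)=CC[C@@H](CO)c1ccoc1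
F4 | step 2 | 3-[(2R)-1-iodo-5-methylhex-4-en-2-yl]furan | CC(C)=CC[C@@H](CI)c1ccoc1
F5 | step 2 | [(2S)-3-methoxy-2-methyl-3-oxopropyl]zinc bromide | Br[Zn]C[C@@H](C)C(=O)OC
F6 | step 4 | methyl (2R,5R)-5-[5-(3,6-dioxocyclohexa-1,4-dien-1-yl)furan-3-yl]-2,8-dimethylnon-7-enoate | CC(C)=CC[C@@H](CC[C@@H](C)C(=O)OC)c1coc(C2=CC(=O)C=CC2=O)c1
F7 | step 5 | (2R,5R)-5-(furan-3-yl)-2,8-dimethylnon-7-enoic acid | CC(C)=CC[C@@H](CC[C@@H](C)C(=O)O)c1ccoc1
F8 | step 5 | 4,4,5,5-tetramethyl-1,3,2-dioxaborolan-2-yl (2R,5R)-2,8-dimethyl-5-[5-(4,4,5,5-tetramethyl-1,3,2-dioxaborolan-2-yl)furan-3-yl]non-7-enoate | CC(C)=CC[C@@H](CC[C@@H](C)C(=O)OB1OC(C)(C)C(C)(C)O1)c1coc(B2OC(C)(C)C(C)(C)O2)c1
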